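**Plan**
1. Cuts: the two silicon-based protecting groups come off. C8=C17 goes back to a C7=C8–C17HO enal (reductive transposition) and then to its aldol. C7–C8 and C9–C10 of ring B are then cut together, giving ring A aldehyde 12 and side-chain enal 17.
2. Enabling feature: in ring B the quaternary C10 is the tertiary-radical (Markovnikov) carbon of a C10=C20 methylene on ring A. C9, C8 and C17 are the β-, α- and formyl carbons of an enal, and C7 is an aldehyde carbon two atoms from C5. One hydrogen-atom transfer therefore triggers radical addition (C9–C10, joining two carbons that are both electrophilic in polar terms) and aldol closure (C7–C8).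
3. Ring A is cut at C5–C6 (Claisen rearrangement from the C20 allylic alcohol), at C5=C10 (aldol condensation of a dialdehyde) and at C3–C4 (iridium-catalysed coupling of hex-5-en-1-ol with isoprene monoxide).
4. Forward order: C3–C4 coupling, acid/ester/acetate set-up, ring A closure, C5 side chain, ring B annulation (which also attaches the C11–C16 chain), methylene formation, deprotection.
5. Stereochemistry: C3 and C4 come from the chiral iridium catalyst. C5 comes from C3/C4 in the Claisen step. C10 and C9 come from C4/C5 in the annulation. The 13E alkene comes from geraniol.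

Key step: step 12

Remark: labdane numbering (C1–C20; α below and β above the plane, C20 β) is used for all intermediates. TMSE = 2-(trimethylsilyl)ethyl, TBDPS = tert-butyldiphenylsilyl.
Assumption: the (S)-Tol-BINAP iridium catalyst is taken to give the (2R,3R) diol 3; should the sense of induction be the opposite, the (R)-ligand is used and nothing else changes.

Step 1
Reactants: 1 hex-5-en-1-ol; 2 2-methyl-2-vinyloxirane (isoprene monoxide, racemic)
Product: 3 (2R,3R)-2-ethenyl-2-methyloct-7-ene-1,3-diol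
Conditions: Ir(η3-allyl)[(S)-Tol-BINAP](C,O-4-chloro-3-nitrobenzoate) (5 mol %), K3PO4 (5 mol %), 2 (3 equiv), THF, 60 °C
Reagents that add atoms: none
Why: Iridium-catalysed transfer-hydrogenative carbonyl tert-(hydroxy)prenylation: the catalyst dehydrogenates 1 to hex-5-enal, opens the vinyl epoxide to an (E)-σ-allyliridium species and joins the two through a closed chair transition state, so the C3 carbinol and the quaternary C4 arise together as the anti diastereomer (CH2OH anti, CH3 syn to OH) with the absolute sense fixed by the ligand.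

Step 2
Reactants: 3 (2R,3R)-2-ethenyl-2-methyloct-7-ene-1,3-diol
Product: 5 (2S,3R)-2-ethenyl-3-hydroxy-2-methyloct-7-enoic acid, via hydroxy aldehyde 4 (not isolated)
Conditions: TEMPO (20 mol %), PhI(OAc)2 (2.2 equiv), MeCN/H2O 1:1, rt
Reagents that add atoms: water, O
Why: Oxoammonium (TEMPO/PhI(OAc)2) oxidation in aqueous acetonitrile prefers the primary alcohol over the hindered secondary carbinol and carries the aldehyde hydrate on to the acid without touching the alkenes or the stereocentres.

Step 3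
Reactants: 5 (2S,3R)-2-ethenyl-3-hydroxy-2-methyloct-7-enoic acid
Product: 6 2-(trimethylsilyl)ethyl (2S,3R)-2-ethenyl-3-hydroxy-2-methyloct-7-enoate
Conditions: Cl3CC(=NH)OCH2CH2SiMe3 (1.5 equiv), toluene, 100 °C
Reagents that add atoms: 2-(trimethylsilyl)ethyl 2,2,2-trichloroacetimidate, C[Si](C)(C)CCOC(=N)C(Cl)(Cl)Cl
Why: Promoter-free O-alkylation of a carboxylic acid by a trichloroacetimidate forms the bond at the unhindered CH2 of the reagent, so the neopentyl carboxyl needs no acyl activation (no β-lactone pathway) and the much less acidic C3 hydroxyl stays free.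

Step 4
Reactants: 6 2-(trimethylsilyl)ethyl (2S,3R)-2-ethenyl-3-hydroxy-2-methyloct-7-enoate
Product: 7 2-(trimethylsilyl)ethyl (2S,3R)-3-acetoxy-2-ethenyl-2-methyloct-7-enoate
Conditions: Ac2O, Et3N, DMAP (10 mol %), CH2Cl2, rt
Reagents that add atoms: acetic anhydride, CC(=O)OC(C)=O
Why: DMAP-catalysed acetylation acylates the hindered secondary alcohol at oxygen, so C3 keeps its configuration, and the quaternary C4 excludes β-elimination.

Step 5
Reactants: 7 2-(trimethylsilyl)ethyl (2S,3R)-3-acetoxy-2-ethenyl-2-methyloct-7-enoate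
Product: 9 2-(trimethylsilyl)ethyl (1S,6R)-6-acetoxy-3-formyl-1-methylcyclohex-2-ene-1-carboxylate, via dialdehyde 8 (not isolated)
Conditions: O3, CH2Cl2, −78 °C; PPh3 (2.2 equiv), −78 °C to rt; solvent change to toluene, Bn2NH·CF3CO2H (20 mol %), rt to 40 °C
Reagents that add atoms: ozone, [O-][O+]=O
Why: Ozonolysis turns both terminal alkenes into aldehydes, and in 8 only C10 can become the enamine carbon while the C5 formyl group on quaternary C4 has no α-hydrogen, so the amine-salt-catalysed intramolecular aldol condensation (6-(enolexo)-exo-trig) can close only ring A with the C5=C10 double bond, leaving C3 and C4 untouched.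

Step 6
Reactants: 9 2-(trimethylsilyl)ethyl (1S,6R)-6-acetoxy-3-formyl-1-methylcyclohex-2-ene-1-carboxylate
Product: 10 2-(trimethylsilyl)ethyl (1S,6R)-6-acetoxy-3-(hydroxymethyl)-1-methylcyclohex-2-ene-1-carboxylate
Conditions: NaBH4, CeCl3·7H2O, MeOH, −20 °C
Reagents that add atoms: none
Why: Luche reduction gives clean 1,2-reduction of the enal to the C20 allylic alcohol and leaves the acetate and the hindered ester alone.

Step 7
Reactants: 10 2-(trimethylsilyl)ethyl (1S,6R)-6-acetoxy-3-(hydroxymethyl)-1-methylcyclohex-2-ene-1-carboxylate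
Product: 12 2-(trimethylsilyl)ethyl (1S,2R,6R)-6-acetoxy-1-methyl-3-methylidene-2-(2-oxoethyl)cyclohexane-1-carboxylate, via allyl vinyl ether 11 (not isolated)
Conditions: butyl vinyl ether (excess), Pd(OAc)2 (5 mol %), 1,10-phenanthroline (5 mol %), 60 °C; filtration through basic alumina, evaporation; xylenes, 145 °C (sealed tube)
Reagents that add atoms: butyl vinyl ether, C=COCCCC
Why: Vinyl ether exchange catalysed by divalent palladium gives 11, whose aliphatic Claisen rearrangement forms C5–C6, unveils the C7 aldehyde and moves the double bond to C10=C20 in one stroke; in the favoured half-chair of ring A (3-OAc equatorial, 4-CO2TMSE pseudoaxial on the α face) the new bond forms axially on the β face, anti to the ester and directly into a chair, whereas α attack would need the other half-chair and a 1,3-diaxial clash with the acetate, so C5 is set with 5α-H.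

Step 8
Reactants: 13 geraniol
Product: 14 tert-butyl{[(2E)-3,7-dimethylocta-2,6-dien-1-yl]oxy}diphenylsilane
Conditions: TBDPSCl, imidazole, DMF, rt
Reagents that add atoms: tert-butyl(chloro)diphenylsilane, CC(C)(C)[Si](Cl)(c1ccccc1)c1ccccc1
Why: Standard imidazole-promoted silylation of a primary allylic alcohol keeps the E alkene that becomes C13=C14.

Step 9
Reactants: 14 tert-butyl{[(2E)-3,7-dimethylocta-2,6-dien-1-yl]oxy}diphenylsilane
Product: 15 tert-butyl{[(2E)-5-(3,3-dimethyloxiran-2-yl)-3-methylpent-2-en-1-yl]oxy}diphenylsilane (racemic at the epoxide)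
Conditions: mCPBA (1.0 equiv), CH2Cl2, −20 to 0 °C
Reagents that add atoms: 3-chloroperoxybenzoic acid, O=C(OO)c1cccc(Cl)c1
Why: Prilezhaev epoxidation takes the electron-richer distal alkene of geranyl derivatives in preference to the alkene deactivated by the allylic oxygen, and the new stereocentre is destroyed in step 10.

Step 10
Reactants: 15 tert-butyl{[(2E)-5-(3,3-dimethyloxiran-2-yl)-3-methylpent-2-en-1-yl]oxy}diphenylsilane
Product: 16 (4E)-6-[(tert-butyldiphenylsilyl)oxy]-4-methylhex-4-enal
Conditions: H5IO6, THF/H2O, 0 °C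
Reagents that add atoms: none
Why: Periodic acid opens the epoxide to the glycol and cleaves it in the same pot (Malaprade-type cleavage), a standard degradation of geranyl 6,7-epoxides that spares the silyl ether and the remaining alkene.

Step 11
Reactants: 16 (4E)-6-[(tert-butyldiphenylsilyl)oxy]-4-methylhex-4-enal
Product: 17 (2E,6E)-8-[(tert-butyldiphenylsilyl)oxy]-6-methylocta-2,6-dienal
Conditions: Ph3P=CHCHO, toluene, 80 °C
Reagents that add atoms: (triphenylphosphoranylidene)acetaldehyde, O=CC=P(c1ccccc1)(c1ccccc1)c1ccccc1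
Why: Wittig reaction with the stabilised formyl ylide gives the E enal that carries C9, C8 and C17.

Step 12
Reactants: 12 2-(trimethylsilyl)ethyl (1S,2R,6R)-6-acetoxy-1-methyl-3-methylidene-2-(2-oxoethyl)cyclohexane-1-carboxylate; 17 (2E,6E)-8-[(tert-butyldiphenylsilyl)oxy]-6-methylocta-2,6-dienal
Product: 20 TMSE 3α-acetoxy-7β-hydroxy-17-oxo-15-(TBDPS-oxy)labd-13E-en-18-oate (8-formyl group equatorial), via C10 radical 18 (not isolated), via iron enolate 19 (not isolated)
Conditions: Fe(acac)3 (25 mol %), PhSiH2(Oi-Pr) (2.5 equiv), 17 (2 equiv), i-PrOH/1,2-dichloroethane, argon, 0 °C to rt, dilute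
Reagents that add atoms: none
Why: The iron hydride formed from Fe(acac)3 and the silane delivers H• to C20 of the 1,1-disubstituted alkene of 12 (Markovnikov MHAT), tertiary radical 18 adds to the β-carbon C9 of enal 17 (Giese addition, C9–C10), the resulting α-formyl radical is reduced by divalent iron to enolate 19, and 19 attacks the tethered C7 aldehyde (C7–C8), after which 2-propanol frees the alkoxide and returns trivalent iron. The closest known reaction type is the iron-catalysed HAT-initiated radical–polar crossover annulation of γ,δ-unsaturated aldehydes with α,β-unsaturated carbonyl compounds, of which this is a direct application. Ring B closes in the aldol event, a 6-(enolexo)-exo-trig closure through a chair in which C6 and C9 are both equatorial on ring A. C10 is controlled by ring A, because the acceptor approaches the radical on the α face, anti to the C5 side chain and away from the axial 4β-methyl group, which leaves the 10β-methyl group and the trans ring fusion; C9 is controlled by the staggered addition geometry, in which its hydrogen points toward ring A, the slim sp2 arm C8 takes the crowded flank beside C5/C6 (the only rotamer from which C8 reaches C7) and the sp3 chain C11 takes the open flank beside C1, so that the chain ends equatorial (9α-H). C7 and C8 are expected with hydroxyl and formyl groups equatorial from the chair closure, but both centres are erased in step 13. The step needs HAT at C10=C20 rather than at C13=C14 and ring closure rather than intermolecular aldol reaction: the trisubstituted C13=C14 alkene is more hindered, inductively deactivated by its allylic oxygen and shielded by the TBDPS group, and the six-membered intramolecular closure outruns any bimolecular reaction of 19 in dilute solution.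

Step 13
Reactants: 20 TMSE 3α-acetoxy-7β-hydroxy-17-oxo-15-(TBDPS-oxy)labd-13E-en-18-oate
Product: 22 TMSE 3α-acetoxy-17-oxo-15-(TBDPS-oxy)labda-7,13E-dien-18-oate, via mesylate 21 (not isolated)
Conditions: MsCl, Et3N, CH2Cl2, −20 °C; then DBU, 0 °C to rt
Reagents that add atoms: methanesulfonyl chloride, CS(=O)(=O)Cl (its atoms stay only in 21)
Why: Mesylation followed by E1cB elimination through the acidic C8–H can give only the conjugated C7=C8 enal, and C9, which sits on the α-carbon of the enal and is not vinylogously acidic, is not epimerised.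

Step 14
Reactants: 22 TMSE 3α-acetoxy-17-oxo-15-(TBDPS-oxy)labda-7,13E-dien-18-oate
Product: 23 N-tosylhydrazone of 22 (E at C17=N)
Conditions: TsNHNH2 (1.05 equiv), THF, 4 Å molecular sieves, rt
Reagents that add atoms: 4-methylbenzenesulfonohydrazide, Cc1ccc(cc1)S(=O)(=O)NN
Why: Condensation of the only aldehyde with tosylhydrazide is fast at room temperature, and the α,β-disubstituted ring enal resists conjugate addition.

Step 15
Reactants: 23 N-tosylhydrazone of 22
Product: 25 TMSE 3α-acetoxy-15-(TBDPS-oxy)labda-8(17),13E-dien-18-oate, via allylic diazene 24 (not isolated)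
Conditions: catecholborane (2 equiv), CHCl3, −40 to 0 °C; then NaOAc·3H2O, 0 to 40 °C
Reagents that add atoms: none
Why: Alkene-transposing reduction of an α,β-unsaturated tosylhydrazone: hydride adds to C17, loss of sulfinate gives allylic diazene 24, and its retro-ene loss of N2 hands hydrogen to C7 and moves the double bond to C8=C17, without making or touching a stereocentre and without reducing esters or isolated alkenes.

Step 16
Reactants: 25 TMSE 3α-acetoxy-15-(TBDPS-oxy)labda-8(17),13E-dien-18-oate
Product: 26 3α-acetoxy-15-hydroxylabda-8(17),13E-dien-18-oic acid (target)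
Conditions: TBAF (4 equiv), THF, 0 °C to rt; dilute aq HCl to pH 4
Reagents that add atoms: none
Why: Fluoride attacks silicon in both groups (β-elimination of the TMSE ester, Si–O cleavage of the TBDPS ether), so the hindered carboxyl is freed without acyl substitution and the hindered axial acetate next to quaternary C4 should survive.

**Compound list**
1 | hex-5-en-1-ol | C=CCCCCO | starting material
2 | 2-methyl-2-vinyloxirane (racemic) | CC1(C=C)CO1 | starting material
3 | (2R,3R)-2-ethenyl-2-methyloct-7-ene-1,3-diol | C=C[C@](C)(CO)[C@H](O)CCCC=C | intermediate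
4 | (2S,3R)-2-ethenyl-3-hydroxy-2-methyloct-7-enal (not isolated) | C=C[C@](C)(C=O)[C@H](O)CCCC=C | intermediate
5 | (2S,3R)-2-ethenyl-3-hydroxy-2-methyloct-7-enoic acid | C=C[C@](C)(C(=O)O)[C@H](O)CCCC=C | intermediate
6 | 2-(trimethylsilyl)ethyl (2S,3R)-2-ethenyl-3-hydroxy-2-methyloct-7-enoate | C=C[C@](C)(C(=O)OCC[Si](C)(C)C)[C@H](O)CCCC=C | intermediate
7 | 2-(trimethylsilyl)ethyl (2S,3R)-3-acetoxy-2-ethenyl-2-methyloct-7-enoate | C=C[C@](C)(C(=O)OCC[Si](C)(C)C)[C@H](OC(C)=O)CCCC=C | intermediate
8 | 2-(trimethylsilyl)ethyl (2R,3R)-3-acetoxy-2-formyl-2-methyl-7-oxoheptanoate (not isolated) | O=C[C@](C)(C(=O)OCC[Si](C)(C)C)[C@H](OC(C)=O)CCCC=O | intermediate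
9 | 2-(trimethylsilyl)ethyl (1S,6R)-6-acetoxy-3-formyl-1-methylcyclohex-2-ene-1-carboxylate | O=CC1=C[C@](C)(C(=O)OCC[Si](C)(C)C)[C@H](OC(C)=O)CC1 | intermediate
10 | 2-(trimethylsilyl)ethyl (1S,6R)-6-acetoxy-3-(hydroxymethyl)-1-methylcyclohex-2-ene-1-carboxylate | OCC1=C[C@](C)(C(=O)OCC[Si](C)(C)C)[C@H](OC(C)=O)CC1 | intermediate
11 | 2-(trimethylsilyl)ethyl (1S,6R)-6-acetoxy-3-[(ethenyloxy)methyl]-1-methylcyclohex-2-ene-1-carboxylate (not isolated) | C=COCC1=C[C@](C)(C(=O)OCC[Si](C)(C)C)[C@H](OC(C)=O)CC1 | intermediate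
12 | 2-(trimethylsilyl)ethyl (1S,2R,6R)-6-acetoxy-1-methyl-3-methylidene-2-(2-oxoethyl)cyclohexane-1-carboxylate | O=CC[C@@H]1C(=C)CC[C@@H](OC(C)=O)[C@@]1(C)C(=O)OCC[Si](C)(C)C | intermediate
13 | geraniol | CC(C)=CCC/C(C)=C/CO | starting material
14 | tert-butyl{[(2E)-3,7-dimethylocta-2,6-dien-1-yl]oxy}diphenylsilane | CC(C)=CCC/C(C)=C/CO[Si](c1ccccc1)(c1ccccc1)C(C)(C)C | intermediate
15 | tert-butyl{[(2E)-5-(3,3-dimethyloxiran-2-yl)-3-methylpent-2-en-1-yl]oxy}diphenylsilane (racemic epoxide) | CC1(C)OC1CC/C(C)=C/CO[Si](c1ccccc1)(c1ccccc1)C(C)(C)C | intermediate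
16 | (4E)-6-[(tert-butyldiphenylsilyl)oxy]-4-methylhex-4-enal | O=CCC/C(C)=C/CO[Si](c1ccccc1)(c1ccccc1)C(C)(C)C | intermediate
17 | (2E,6E)-8-[(tert-butyldiphenylsilyl)oxy]-6-methylocta-2,6-dienal | O=C/C=C/CC/C(C)=C/CO[Si](c1ccccc1)(c1ccccc1)C(C)(C)C | intermediate
18 | tertiary C10 radical from 12 (not isolated) | O=CC[C@@H]1[C](C)CC[C@@H](OC(C)=O)[C@@]1(C)C(=O)OCC[Si](C)(C)C | intermediate
19 | open-chain Giese adduct as its enolate, iron counter-ion omitted, enolate geometry open (not isolated) | O=CC[C@@H]1[C@](C)(CC[C@@H](OC(C)=O)[C@@]1(C)C(=O)OCC[Si](C)(C)C)[C@H](C=C[O-])CC/C(C)=C/CO[Si](c1ccccc1)(c1ccccc1)C(C)(C)C | intermediate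
20 | TMSE 3α-acetoxy-7β-hydroxy-17-oxo-15-(TBDPS-oxy)labd-13E-en-18-oate (5α-H, 9α-H, 10β-Me, 8β-H) | O=C[C@@H]1[C@@H](O)C[C@@H]2[C@](C)(CC[C@@H](OC(C)=O)[C@@]2(C)C(=O)OCC[Si](C)(C)C)[C@H]1CC/C(C)=C/CO[Si](c1ccccc1)(c1ccccc1)C(C)(C)C | intermediate
21 | 7-O-mesylate of 20 (not isolated) | O=C[C@@H]1[C@@H](OS(C)(=O)=O)C[C@@H]2[C@](C)(CC[C@@H](OC(C)=O)[C@@]2(C)C(=O)OCC[Si](C)(C)C)[C@H]1CC/C(C)=C/CO[Si](c1ccccc1)(c1ccccc1)C(C)(C)C | intermediate
22 | TMSE 3α-acetoxy-17-oxo-15-(TBDPS-oxy)labda-7,13E-dien-18-oate | O=CC1=CC[C@@H]2[C@](C)(CC[C@@H](OC(C)=O)[C@@]2(C)C(=O)OCC[Si](C)(C)C)[C@H]1CC/C(C)=C/CO[Si](c1ccccc1)(c1ccccc1)C(C)(C)C | intermediate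
23 | N-tosylhydrazone of 22 | Cc1ccc(cc1)S(=O)(=O)N/N=C/C1=CC[C@@H]2[C@](C)(CC[C@@H](OC(C)=O)[C@@]2(C)C(=O)OCC[Si](C)(C)C)[C@H]1CC/C(C)=C/CO[Si](c1ccccc1)(c1ccccc1)C(C)(C)C | intermediate
24 | C17 allylic diazene (not isolated) | N=NCC1=CC[C@@H]2[C@](C)(CC[C@@H](OC(C)=O)[C@@]2(C)C(=O)OCC[Si](C)(C)C)[C@H]1CC/C(C)=C/CO[Si](c1ccccc1)(c1ccccc1)C(C)(C)C | intermediate
25 | TMSE 3α-acetoxy-15-(TBDPS-oxy)labda-8(17),13E-dien-18-oate | C=C1CC[C@@H]2[C@](C)(CC[C@@H](OC(C)=O)[C@@]2(C)C(=O)OCC[Si](C)(C)C)[C@H]1CC/C(C)=C/CO[Si](c1ccccc1)(c1ccccc1)C(C)(C)C | intermediate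
26 | (1S,2R,4aR,5S,8aR)-2-acetoxy-5-[(3E)-5-hydroxy-3-methylpent-3-en-1-yl]-1,4a-dimethyl-6-methylidenedecahydronaphthalene-1-carboxylic acid | C=C1CC[C@@H]2[C@](C)(CC[C@@H](OC(C)=O)[C@@]2(C)C(=O)O)[C@H]1CC/C(C)=C/CO | target

Total step count: 16. Longest linear sequence: 12 steps (steps 1–7 and 12–16); steps 8–11 form the convergent branch.

**Steps most likely to fail**

Step 12.
- Risk: capture of the hindered tertiary radical by the β-substituted enal may be slower than its reduction. Facial discrimination at C9 may be weak. Hydrogen-atom transfer may stray to the side-chain alkene.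
- Fallback (sets out from 16 and 12, comes back at 25): C9 is kept sp2 during the annulation and is configured afterwards by intramolecular hydrogen delivery.
- Aldehyde 16 is homologated with the Ohira–Bestmann reagent (K2CO3, MeOH) to tert-butyl{[(2E)-3-methylhept-2-en-6-yn-1-yl]oxy}diphenylsilane F1. Deprotonation (n-BuLi) and formylation (DMF) then give (6E)-8-[(tert-butyldiphenylsilyl)oxy]-6-methyloct-6-en-2-ynal F2.
- Under the conditions of step 12, radical 18 should add to the unhindered sp carbon of F2. The allenolate should then close onto C7 to give TMSE 3α-acetoxy-7β-hydroxy-17-oxo-15-(TBDPS-oxy)labda-8,13E-dien-18-oate F3.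
- TsNHNH2 gives the N-tosylhydrazone of the hydroxy enal F4. Catecholborane followed by NaOAc·3H2O gives TMSE 3α-acetoxy-7β-hydroxy-15-(TBDPS-oxy)labda-8(17),13E-dien-18-oate F5. Here the diazene on C17 hands its hydrogen to C9 on the α face, opposite the axial C10 methyl group.
- ClCO2Me/pyridine gives the 7-O-methyl carbonate F6. Formate hydrogenolysis (Pd(OAc)2, PBu3, HCO2H, Et3N, THF) places hydride on the more substituted allyl terminus C7 and returns 25.

Step 7.
- Risk: vinyl transfer may be incomplete, the [3,3] shift next to the quaternary carbon may be sluggish, and the aldehyde may degrade at the temperature required.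
- Fallback (sets out from 10, comes back at 12): the rearrangement is run at the amide oxidation level. Alcohol 10 is heated with N,N-dimethylacetamide dimethyl acetal in toluene at 110 °C (Eschenmoser–Claisen rearrangement, same face selection). This gives 2-(trimethylsilyl)ethyl (1S,2R,6R)-6-acetoxy-2-[2-(dimethylamino)-2-oxoethyl]-1-methyl-3-methylidenecyclohexane-1-carboxylate F7.
- The tertiary amide alone is then reduced to aldehyde 12 with Cp2Zr(H)Cl in THF at rt. This reduction is faster than hydrozirconation of the 1,1-disubstituted alkene and spares both esters.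

Step 5.
- Risk: the α-formyl ester may lose its formyl group (retro-Claisen cleavage), or the dialdehyde may oligomerise during the amine-catalysed condensation.
- Fallback (sets out from 7, comes back at 10): ring A is closed by metathesis instead, so the C5 formyl ester is never made. OsO4 (cat.)/NaIO4/2,6-lutidine cleaves only the unhindered terminal alkene to 2-(trimethylsilyl)ethyl (2S,3R)-3-acetoxy-2-ethenyl-2-methyl-7-oxoheptanoate F8.
- Organocatalytic α-methylenation (aqueous formaldehyde, pyrrolidine/propionic acid) gives 2-(trimethylsilyl)ethyl (2S,3R)-3-acetoxy-2-ethenyl-6-formyl-2-methylhept-6-enoate F9. Luche reduction gives 2-(trimethylsilyl)ethyl (2S,3R)-3-acetoxy-2-ethenyl-6-(hydroxymethyl)-2-methylhept-6-enoate F10.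
- Ring-closing metathesis with the second-generation Grubbs catalyst (toluene, 80 °C) gives 10.

**Further compounds**
F1 | step 12 | tert-butyl{[(2E)-3-methylhept-2-en-6-yn-1-yl]oxy}diphenylsilane | C#CCC/C(C)=C/CO[Si](c1ccccc1)(c1ccccc1)C(C)(C)C
F2 | step 12 | (6E)-8-[(tert-butyldiphenylsilyl)oxy]-6-methyloct-6-en-2-ynal | O=CC#CCC/C(C)=C/CO[Si](c1ccccc1)(c1ccccc1)C(C)(C)C
F3 | step 12 | TMSE 3α-acetoxy-7β-hydroxy-17-oxo-15-(TBDPS-oxy)labda-8,13E-dien-18-oate | O=CC1=C(CC/C(C)=C/CO[Si](c2ccccc2)(c2ccccc2)C(C)(C)C)[C@@]2(C)CC[C@@H](OC(C)=O)[C@@](C)(C(=O)OCC[Si](C)(C)C)[C@@H]2C[C@@H]1O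
F4 | step 12 | N-tosylhydrazone of the hydroxy enal | Cc1ccc(cc1)S(=O)(=O)N/N=C/C1=C(CC/C(C)=C/CO[Si](c2ccccc2)(c2ccccc2)C(C)(C)C)[C@@]2(C)CC[C@@H](OC(C)=O)[C@@](C)(C(=O)OCC[Si](C)(C)C)[C@@H]2C[C@@H]1O
F5 | step 12 | TMSE 3α-acetoxy-7β-hydroxy-15-(TBDPS-oxy)labda-8(17),13E-dien-18-oate | C=C1[C@@H](O)C[C@@H]2[C@](C)(CC[C@@H](OC(C)=O)[C@@]2(C)C(=O)OCC[Si](C)(C)C)[C@H]1CC/C(C)=C/CO[Si](c1ccccc1)(c1ccccc1)C(C)(C)C
F6 | step 12 | 7-O-methyl carbonate | C=C1[C@@H](OC(=O)OC)C[C@@H]2[C@](C)(CC[C@@H](OC(C)=O)[C@@]2(C)C(=O)OCC[Si](C)(C)C)[C@H]1CC/C(C)=C/CO[Si](c1ccccc1)(c1ccccc1)C(C)(C)C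
F7 | step 7 | 2-(trimethylsilyl)ethyl (1S,2R,6R)-6-acetoxy-2-[2-(dimethylamino)-2-oxoethyl]-1-methyl-3-methylidenecyclohexane-1-carboxylate | CN(C)C(=O)C[C@@H]1C(=C)CC[C@@H](OC(C)=O)[C@@]1(C)C(=O)OCC[Si](C)(C)C
F8 | step 5 | 2-(trimethylsilyl)ethyl (2S,3R)-3-acetoxy-2-ethenyl-2-methyl-7-oxoheptanoate | C=C[C@](C)(C(=O)OCC[Si](C)(C)C)[C@H](OC(C)=O)CCCC=O
F9 | step 5 | 2-(trimethylsilyl)ethyl (2S,3R)-3-acetoxy-2-ethenyl-6-formyl-2-methylhept-6-enoate | C=C[C@](C)(C(=O)OCC[Si](C)(C)C)[C@H](OC(C)=O)CCC(=C)C=O
F10 | step 5 | 2-(trimethylsilyl)ethyl (2S,3R)-3-acetoxy-2-ethenyl-6-(hydroxymethyl)-2-methylhept-6-enoate | C=C[C@](C)(C(=O)OCC[Si](C)(C)C)[C@H](OC(C)=O)CCC(=C)CO
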